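**Plan**

- Retrosynthesis: the C5–OH and C7–OH bonds are traced back (through benzyl ethers) to C–F bonds. Ring C is then cut at O1–C8a and at C3–C4, giving 2,4,6-trifluoro-3,5-dimethoxybenzoyl chloride and the methyl ketone that carries ring B.
- Enabling feature: on ring A, O1, the 5-OH and the 7-OH lie ortho, ortho and para to the C4 carbonyl. These are the positions at which the fluorides of a 2,4,6-trifluorobenzoyl unit can be displaced by oxygen nucleophiles; C6 and C8 carry their methoxyls from the start.
- Forward: ring A is bought as 2,4,6-trifluorophenol and dressed (two O-methylations, one hydroxylation, one carboxylation). Ring B comes with commercial 3,4,5-trimethoxyacetophenone.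
- Ring C is the only ring made. It closes in the key step by enolate C-acylation followed by intramolecular fluoride displacement; the two remaining fluorides are then exchanged for benzyloxy groups and hydrogenolysed.
- Stereochemistry: the target has no stereocentre and no stereogenic double bond, so none has to be set.

Key step: step 6

Assumption: of the two activated fluorides of the difluoroflavone, the one para to the carbonyl (C7) is taken to be displaced first in step 7; the order has no bearing on the product of that step because both are exchanged.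

**Step 1**
Reactants: 1 2,4,6-trifluorophenol
Product: 2 1,3,5-trifluoro-2-methoxybenzene (2,4,6-trifluoroanisole)
Conditions: MeI, K2CO3, acetone, 40 °C
Reagents that add atoms: iodomethane, CI
Why: Williamson O-methylation of the acidic fluorophenol through its potassium phenoxide (SN2 on MeI) should be clean, since the ring offers no other site for alkylation.

**Step 2**
Reactants: 2 1,3,5-trifluoro-2-methoxybenzene
Product: 5 2,4,6-trifluoro-3-methoxyphenol, via aryllithium 3 (not isolated), via lithium aryltrimethoxyborate 4 (not isolated)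
Conditions: n-BuLi, THF, −78 °C; B(OMe)3, −78 → 0 °C; AcOH, 30% aq. H2O2, 0 °C → rt
Reagents that add atoms: hydrogen peroxide, OO
Why: Lithiation of the C–H flanked by two fluorines (the two such sites are equivalent), borylation and oxidative 1,2-shift of the aryl group from boron to oxygen is a standard one-flask arene hydroxylation; the cold lithiation avoids aryne formation and the acidic peroxide avoids base-induced protodeboronation.

**Step 3**
Reactants: 5 2,4,6-trifluoro-3-methoxyphenol
Product: 6 1,3,5-trifluoro-2,4-dimethoxybenzene
Conditions: MeI, K2CO3, DMF, rt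
Reagents that add atoms: iodomethane, CI
Why: A second Williamson O-methylation of a still more acidic fluorophenol should proceed as in step 1.

**Step 4**
Reactants: 6 1,3,5-trifluoro-2,4-dimethoxybenzene
Product: 8 2,4,6-trifluoro-3,5-dimethoxybenzoic acid, via aryllithium 7 (not isolated)
Conditions: n-BuLi, THF, −78 °C; CO2 (g), −78 °C → rt; aq. HCl
Reagents that add atoms: carbon dioxide, O=C=O
Why: The single remaining ring hydrogen sits between two fluorines, so deprotonation is regiochemically unambiguous, and carboxylation of the 2,6-difluoroaryllithium with CO2 is a standard lithiation–carboxylation.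

**Step 5**
Reactants: 8 2,4,6-trifluoro-3,5-dimethoxybenzoic acid
Product: 9 2,4,6-trifluoro-3,5-dimethoxybenzoyl chloride
Conditions: (COCl)2, DMF (cat.), CH2Cl2, 0 °C → rt; volatiles removed, used crude
Reagents that add atoms: oxalyl chloride, O=C(Cl)C(=O)Cl
Why: Acid chloride formation with oxalyl chloride under chloroiminium catalysis by DMF gives only gaseous by-products and leaves the aryl fluorides and methyl ethers untouched.

**Step 6**
Reactants: 10 1-(3,4,5-trimethoxyphenyl)ethanone; 9 2,4,6-trifluoro-3,5-dimethoxybenzoyl chloride
Product: 13 5,7-difluoro-6,8-dimethoxy-2-(3,4,5-trimethoxyphenyl)-4H-chromen-4-one, via lithium enolate 11 (not isolated), via 1,3-diketone 12 (not isolated)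
Conditions: 10, LiN(SiMe3)2 (2.05 equiv), THF, −78 °C; 9, −78 → 0 °C; then K2CO3, DMF, 70 °C
Reagents that add atoms: none
Why: The lithium enolate 11 attacks the acid chloride at carbon (Claisen-type C-acylation through a tetrahedral intermediate, C3–C4), and the second equivalent of LiN(SiMe3)2 at once converts the more acidic diketone 12 into its chelated lithium diketonate, which shields it from a second acylation. On warming in DMF the enolate oxygen on C2 adds to C8a, an ortho C–F carbon, to give an anionic sigma-adduct stabilised by the C4 carbonyl, and loss of fluoride restores the arene (intramolecular SNAr, O1–C8a); K2CO3 loosens the lithium chelate by cation exchange and is regained in the net balance. The closest known reaction type is the acylation of ketone enolates with 2-fluorobenzoyl chlorides followed by base-induced fluoride displacement to chromones, flavones and polyfluoroflavones. Ring C closes as a six-membered ring by addition across the C4a=C8a bond of the arene (formally 6-endo-trig, with the fluoride leaving group outside the new ring), the only ring size the diketonate can reach. No stereocentre is formed. The step needs C- over O-acylation, secured by the lithium counter-ion in THF at −78 °C and the excess of amide base, and ortho over para fluoride displacement, secured because only the two equivalent ortho fluorines lie within reach of the enolate oxygen; the two methoxyls make the ring less electrophilic than the polyfluoro precedents, which is why the closure is driven by heat in DMF.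

**Step 7**
Reactants: 13 5,7-difluoro-6,8-dimethoxy-2-(3,4,5-trimethoxyphenyl)-4H-chromen-4-one
Product: 15 5,7-bis(benzyloxy)-6,8-dimethoxy-2-(3,4,5-trimethoxyphenyl)-4H-chromen-4-one, via 7-benzyloxy-5-fluoro mono-ether 14 (not isolated)
Conditions: BnOH (2.5 equiv), NaH (2.3 equiv), DMF, 0 °C; then 13, 0 → 60 °C
Reagents that add atoms: benzyl alcohol, OCc1ccccc1
Why: Twofold SNAr (addition–elimination) by benzyloxide at C7 and C5, the positions para and ortho to the C4 carbonyl, is the known reactivity of 5- and 7-fluorochromones towards alkoxides; alkoxide addition at C2 is reversible and the methyl ethers are inert under these conditions.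

**Step 8**
Reactants: 15 5,7-bis(benzyloxy)-6,8-dimethoxy-2-(3,4,5-trimethoxyphenyl)-4H-chromen-4-one
Product: 16 5,7-dihydroxy-6,8-dimethoxy-2-(3,4,5-trimethoxyphenyl)-4H-chromen-4-one (5,7-dihydroxy-6,8,3',4',5'-pentamethoxyflavone)
Conditions: H2 (1 atm), Pd/C (palladium metal on carbon), EtOAc–MeOH, rt, stopped at full conversion
Reagents that add atoms: none
Why: Catalytic hydrogenolysis of the two benzyl aryl ethers over palladium should free the 5- and 7-hydroxyls while the methyl ethers and, at ambient pressure with monitoring, the C2=C3 bond of the flavone stay intact.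

**Compound list**

1 | 2,4,6-trifluorophenol | Oc1c(F)cc(F)cc1F | starting material
2 | 1,3,5-trifluoro-2-methoxybenzene (2,4,6-trifluoroanisole) | COc1c(F)cc(F)cc1F | intermediate
3 | (2,4,6-trifluoro-3-methoxyphenyl)lithium | [Li]c1c(F)cc(F)c(OC)c1F | intermediate (not isolated)
4 | lithium trimethoxy(2,4,6-trifluoro-3-methoxyphenyl)borate | [Li+].CO[B-](OC)(OC)c1c(F)cc(F)c(OC)c1F | intermediate (not isolated)
5 | 2,4,6-trifluoro-3-methoxyphenol | COc1c(F)c(O)c(F)cc1F | intermediate
6 | 1,3,5-trifluoro-2,4-dimethoxybenzene | COc1c(F)c(OC)c(F)cc1F | intermediate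
7 | (2,4,6-trifluoro-3,5-dimethoxyphenyl)lithium | [Li]c1c(F)c(OC)c(F)c(OC)c1F | intermediate (not isolated)
8 | 2,4,6-trifluoro-3,5-dimethoxybenzoic acid | COc1c(F)c(OC)c(F)c(C(=O)O)c1F | intermediate
9 | 2,4,6-trifluoro-3,5-dimethoxybenzoyl chloride | COc1c(F)c(OC)c(F)c(C(=O)Cl)c1F | intermediate
10 | 1-(3,4,5-trimethoxyphenyl)ethanone | CC(=O)c1cc(OC)c(OC)c(OC)c1 | starting material
11 | lithium 1-(3,4,5-trimethoxyphenyl)ethen-1-olate | [Li]OC(=C)c1cc(OC)c(OC)c(OC)c1 | intermediate (not isolated)
12 | 1-(2,4,6-trifluoro-3,5-dimethoxyphenyl)-3-(3,4,5-trimethoxyphenyl)propane-1,3-dione (held in the flask as its lithium diketonate) | COc1cc(C(=O)CC(=O)c2c(F)c(OC)c(F)c(OC)c2F)cc(OC)c1OC | intermediate (not isolated)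
13 | 5,7-difluoro-6,8-dimethoxy-2-(3,4,5-trimethoxyphenyl)-4H-chromen-4-one | COc1cc(-c2cc(=O)c3c(F)c(OC)c(F)c(OC)c3o2)cc(OC)c1OC | intermediate
14 | 7-(benzyloxy)-5-fluoro-6,8-dimethoxy-2-(3,4,5-trimethoxyphenyl)-4H-chromen-4-one | COc1cc(-c2cc(=O)c3c(F)c(OC)c(OCc4ccccc4)c(OC)c3o2)cc(OC)c1OC | intermediate (not isolated)
15 | 5,7-bis(benzyloxy)-6,8-dimethoxy-2-(3,4,5-trimethoxyphenyl)-4H-chromen-4-one | COc1cc(-c2cc(=O)c3c(OCc4ccccc4)c(OC)c(OCc4ccccc4)c(OC)c3o2)cc(OC)c1OC | intermediate
16 | 5,7-dihydroxy-6,8-dimethoxy-2-(3,4,5-trimethoxyphenyl)-4H-chromen-4-one | COc1cc(-c2cc(=O)c3c(O)c(OC)c(O)c(OC)c3o2)cc(OC)c1OC | target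

**Summary**

Total step count: 8. Longest linear sequence: 8 steps (1 → 16); ketone 10 enters as bought.

**Steps most likely to fail**

Step 7. Alkoxide addition at C2 may open the pyranone ring, and the second displacement may stall once ring A carries three alkoxy groups. The fallback exchanges one fluoride at a time and delivers the second oxygen with a weakly basic alpha-effect nucleophile instead of an alkoxide. Setting out from 13, one equivalent of sodium benzyloxide in THF at −20 °C should give 14, now isolated. Acetohydroxamic acid and K2CO3 in DMSO at 80 °C should then displace the C5 fluoride to give N-{[7-(benzyloxy)-6,8-dimethoxy-4-oxo-2-(3,4,5-trimethoxyphenyl)-4H-chromen-5-yl]oxy}acetamide F1. Under the same conditions this fragments by a Lossen rearrangement (loss of methyl isocyanate) to 7-(benzyloxy)-5-hydroxy-6,8-dimethoxy-2-(3,4,5-trimethoxyphenyl)-4H-chromen-4-one F2. Hydrogenolysis of its single benzyl ether (H2, Pd/C, EtOAc–MeOH) rejoins the route at 16.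

Step 6. O-acylation or double acylation of the enolate may erode the diketone, and fluoride displacement may be sluggish on the methoxy-deactivated ring. The fallback makes the C3–C4 bond without an enolate. Setting out from 9, an acyl Sonogashira coupling with commercial 5-ethynyl-1,2,3-trimethoxybenzene F3 (PdCl2(PPh3)2, CuI, Et3N, THF, rt) should give the ynone 1-(2,4,6-trifluoro-3,5-dimethoxyphenyl)-3-(3,4,5-trimethoxyphenyl)prop-2-yn-1-one F4. Conjugate addition of diethylamine (EtOH, 0 °C) should give the enaminone (E)-3-(diethylamino)-1-(2,4,6-trifluoro-3,5-dimethoxyphenyl)-3-(3,4,5-trimethoxyphenyl)prop-2-en-1-one F5. Hydrolysis with dilute aqueous HCl in THF gives the diketone 12, this time isolated; K2CO3 in DMF at 70 °C closes ring C and the route is rejoined at 13.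

Step 2. The ortho-fluoro aryllithium may lose LiF to an aryne on warming, and the 2,6-difluoroaryl boron species may be protodeboronated before it is oxidised. The fallback puts the boron on without an organolithium. Setting out from 2 (used in excess to suppress double borylation), iridium-catalysed C–H borylation ([Ir(OMe)(cod)]2, 4,4'-di-tert-butyl-2,2'-bipyridine, B2pin2, THF, 60 °C) should functionalise the C–H between two fluorines and give the isolable pinacol boronate 2-(2,4,6-trifluoro-3-methoxyphenyl)-4,4,5,5-tetramethyl-1,3,2-dioxaborolane F6. Oxidation with aqueous H2O2 in THF–AcOH rejoins the route at 5.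

**Further compounds**

F1 | step 7 | N-{[7-(benzyloxy)-6,8-dimethoxy-4-oxo-2-(3,4,5-trimethoxyphenyl)-4H-chromen-5-yl]oxy}acetamide | COc1cc(-c2cc(=O)c3c(ONC(C)=O)c(OC)c(OCc4ccccc4)c(OC)c3o2)cc(OC)c1OC
F2 | step 7 | 7-(benzyloxy)-5-hydroxy-6,8-dimethoxy-2-(3,4,5-trimethoxyphenyl)-4H-chromen-4-one | COc1cc(-c2cc(=O)c3c(O)c(OC)c(OCc4ccccc4)c(OC)c3o2)cc(OC)c1OC
F3 | step 6 | 5-ethynyl-1,2,3-trimethoxybenzene | C#Cc1cc(OC)c(OC)c(OC)c1
F4 | step 6 | 1-(2,4,6-trifluoro-3,5-dimethoxyphenyl)-3-(3,4,5-trimethoxyphenyl)prop-2-yn-1-one | COc1cc(C#CC(=O)c2c(F)c(OC)c(F)c(OC)c2F)cc(OC)c1OC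
F5 | step 6 | (E)-3-(diethylamino)-1-(2,4,6-trifluoro-3,5-dimethoxyphenyl)-3-(3,4,5-trimethoxyphenyl)prop-2-en-1-one | CCN(CC)/C(=C/C(=O)c1c(F)c(OC)c(F)c(OC)c1F)c1cc(OC)c(OC)c(OC)c1
F6 | step 2 | 2-(2,4,6-trifluoro-3-methoxyphenyl)-4,4,5,5-tetramethyl-1,3,2-dioxaborolane | COc1c(F)cc(F)c(B2OC(C)(C)C(C)(C)O2)c1F
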